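**Strategy.** The plan rests on cutting the C3a–C4 bond of ring A of the benzofuranone. Ring A is the 4,6-dihydroxy (phloroglucinol-type) ring, and that bond sits α to the C3 ketone, where a Claisen-type closure of a β-keto acyl chain would place it. A tethered acylketene, unmasked thermally from a dioxinone, is to acylate C4 of a spiro furan-3(2H)-one (the future C3a). This closes and aromatises ring A in one operation and delivers both phenols free. The precursor is the enantiopure spiro furanone carrying a dioxinonylmethyl group at C5, with all phenols as benzyl ethers and the hemiketal as a benzyl ketal, so that one hydrogenolysis finishes the synthesis.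

Key step: step 13

Assumption: the (hemi)ketal carbon equilibrates (oxocarbenium ion under acid, ring–chain tautomerism once free), so it is drawn throughout with the relative configuration of the target and is taken to settle there in the final hemiketal; the sense of induction in step 9 is to be assigned on the first adduct and the ligand antipode that leads to the drawn configuration used.

Design remarks: the ketal is carried as a benzyl ketal, not a methyl ketal, so that a single hydrogenolysis removes every protecting group. The carbon nucleophile of step 12 is the dianion of the acetylated dioxinone (the 6-(2-oxopropyl) compound), because the dienolate of the parent trimethyldioxinone would give a chain two carbons short of the furanone precursor.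

**Route**

Step 1
Reactants: 1 kaempferol
Product: 2 kaempferol 3,5,7,4'-tetraacetate
Conditions: Ac2O, pyridine, DMAP (cat.), 25 → 60 °C
Reagents that add atoms: acetic anhydride, CC(=O)OC(C)=O
Why: Exhaustive O-acetylation under nucleophilic catalysis also esterifies the chelated 5-OH, so all four hydroxyls are masked alike before one is singled out.

Step 2
Reactants: 2 kaempferol 3,5,7,4'-tetraacetate
Product: 3 3,5,4'-tri-O-acetylkaempferol (7-OH free)
Conditions: PhSH, imidazole, NMP, 0 °C
Reagents that add atoms: none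
Why: Thiolate transesterification removes only the 7-acetate, whose phenoxide is conjugated with the pyranone carbonyl and is the best leaving group; this is a known regioselective deacetylation of flavonoid peracetates.

Step 3
Reactants: 3 3,5,4'-tri-O-acetylkaempferol
Product: 4 3,5,4'-tri-O-acetyl-7-O-(methoxymethyl)kaempferol
Conditions: MOMCl, iPr2NEt, CH2Cl2, 0 → 25 °C
Reagents that add atoms: chloromethyl methyl ether, COCCl
Why: Williamson-type O-alkylation of the single free phenol with an amine base leaves the acetates untouched and puts an acid-labile, base-stable placeholder on O7.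

Step 4
Reactants: 4 3,5,4'-tri-O-acetyl-7-O-(methoxymethyl)kaempferol
Product: 5 3,5,4'-tri-O-benzyl-7-O-(methoxymethyl)kaempferol
Conditions: BnBr, K2CO3, MeOH (4 equiv), DMF, 25 → 70 °C
Reagents that add atoms: benzyl bromide, BrCc1ccccc1
Why: One-pot methanolysis of the three acetates and Williamson benzylation of the freed phenoxides (warming for the chelated 5-OH) exchanges acetyl for benzyl while the MOM ether keeps O7 masked.

Step 5
Reactants: 5 3,5,4'-tri-O-benzyl-7-O-(methoxymethyl)kaempferol
Product: 6 3,5,4'-tri-O-benzylkaempferol (3,5-bis(benzyloxy)-2-[4-(benzyloxy)phenyl]-7-hydroxy-4H-chromen-4-one)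
Conditions: HCl (cat.), MeOH/THF, 40 °C
Reagents that add atoms: none
Why: Acid-catalysed acetal exchange with methanol cleaves the aryl MOM ether while benzyl ethers survive, exposing only the 7-OH that must activate C8 and later close the hemiketal.

Step 6
Reactants: 7 4'-benzyloxyacetophenone
Product: 8 methyl 3-[4-(benzyloxy)phenyl]-3-oxopropanoate
Conditions: NaH, (MeO)2CO, toluene, 100 °C; AcOH
Reagents that add atoms: dimethyl carbonate, COC(=O)OC
Why: Crossed Claisen condensation of the ketone enolate with dimethyl carbonate is driven by irreversible deprotonation of the β-keto ester.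

Step 7
Reactants: 8 methyl 3-[4-(benzyloxy)phenyl]-3-oxopropanoate
Product: 9 methyl 3-[4-(benzyloxy)phenyl]-2-diazo-3-oxopropanoate
Conditions: 4-acetamidobenzenesulfonyl azide, Et3N, MeCN, 0 → 25 °C
Reagents that add atoms: 4-acetamidobenzenesulfonyl azide, CC(=O)Nc1ccc(cc1)S(=O)(=O)N=[N+]=[N-]
Why: Regitz diazo transfer to the doubly activated methylene of the β-keto ester.

Step 8
Reactants: 9 methyl 3-[4-(benzyloxy)phenyl]-2-diazo-3-oxopropanoate
Product: 10 methyl 3-[4-(benzyloxy)phenyl]-2,3-dioxopropanoate
Conditions: dimethyldioxirane, acetone, 0 → 25 °C; then 4 Å MS, toluene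
Reagents that add atoms: dimethyldioxirane, CC1(C)OO1
Why: Oxygen-atom transfer from the dioxirane to the diazo carbon with loss of N2 gives the vicinal tricarbonyl under neutral conditions, and any hydrate is dehydrated over sieves before use.

Step 9
Reactants: 6 3,5,4'-tri-O-benzylkaempferol; 10 methyl 3-[4-(benzyloxy)phenyl]-2,3-dioxopropanoate
Product: 12 methyl (8R,9R)-3,5-bis(benzyloxy)-2,8-bis[4-(benzyloxy)phenyl]-8,9-dihydroxy-4-oxo-8,9-dihydro-4H-furo[2,3-h]chromene-9-carboxylate (hemiketal ester), via open-chain keto alcohol 11 (not isolated)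
Conditions: Cu(OTf)2 (10 mol%), t-Bu-box (11 mol%, the enantiomer that gives the 9R hemiketal ester), 4 Å MS, CH2Cl2, −20 → 25 °C
Reagents that add atoms: none
Why: Catalytic asymmetric Friedel–Crafts hydroxyalkylation in which the divalent copper–bis(oxazoline) Lewis acid chelates the ester and central keto oxygens of 10, so that C8 of the phenol (ortho to the free 7-OH, C6 being shielded by the 5-benzyloxy group) adds to one face of the central carbonyl and sets C9, after which the 7-OH closes onto the aryl ketone as a five-membered hemiketal.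

Step 10
Reactants: 12 hemiketal ester
Product: 13 methyl (8R,9R)-3,5,8-tris(benzyloxy)-2,8-bis[4-(benzyloxy)phenyl]-9-hydroxy-4-oxo-8,9-dihydro-4H-furo[2,3-h]chromene-9-carboxylate (benzyl ketal; 8-aryl trans to the ester)
Conditions: BnOH (10 equiv), CSA (cat.), 4 Å MS, CH2Cl2, 25 °C
Reagents that add atoms: benzyl alcohol, OCc1ccccc1
Why: Acid-catalysed ketalisation through the aryl- and oxygen-stabilised oxocarbenium ion under thermodynamic control caps the hemiketal, which prevents ring opening to the keto phenol in the base step and is later removable by hydrogenolysis.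

Step 11
Reactants: 14 2,2,6-trimethyl-4H-1,3-dioxin-4-one
Product: 15 2,2-dimethyl-6-(2-oxopropyl)-4H-1,3-dioxin-4-one
Conditions: LiHMDS, THF, −78 °C; AcCl, −78 °C
Reagents that add atoms: acetyl chloride, CC(Cl)=O
Why: γ-C-Acylation of the lithium dienolate of the dioxinone with acetyl chloride is the established preparation of this keto-dioxinone.

Step 12
Reactants: 13 benzyl ketal ester; 15 2,2-dimethyl-6-(2-oxopropyl)-4H-1,3-dioxin-4-one
Product: 17 (2S,8'R)-3',5',8'-tris(benzyloxy)-2',8'-bis[4-(benzyloxy)phenyl]-5-[(2,2-dimethyl-4-oxo-4H-1,3-dioxin-6-yl)methyl]-8'H-spiro[furan-2,9'-furo[2,3-h]chromene]-3,4'-dione, via diketo-dioxinone 16 (not isolated)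
Conditions: 15 (4 equiv), LDA (8 equiv), THF, −78 °C; 13, −78 → −20 °C; AcOH, −78 °C; crude, CSA (cat.), 4 Å MS, CH2Cl2, 25 °C
Reagents that add atoms: none
Why: Claisen condensation of the terminal carbon of the 1,3-dicarbonyl dianion with the non-enolisable α-oxygenated methyl ester, followed by acid cyclodehydration of the α'-hydroxy-1,3-diketone (tertiary OH onto the distal ketone, 5-exo, loss of water) to the furan-3(2H)-one, which should outrun aldol aromatisation at the hindered ketone; the quaternary carbinol carbon is untouched.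

Step 13
Reactants: 17 spiro furan-3(2H)-one with dioxinonylmethyl group
Product: 19 (2S,8'R)-3',5',8'-tris(benzyloxy)-2',8'-bis[4-(benzyloxy)phenyl]-4,6-dihydroxy-8'H-spiro[1-benzofuran-2,9'-furo[2,3-h]chromene]-3,4'-dione, via acylketene 18 (not isolated)
Conditions: toluene (0.002 M), 110 °C, slow addition, Ar
Reagents that add atoms: none
Why: Proposed new method: at about 110 °C the dioxinone loses acetone by retro-[4+2] to give acylketene 18, whose ketene carbon is attacked by furanone C4 (the nucleophilic α-carbon of the O1–C5=C4–C3=O vinylogous ester) or, after enolisation of the side-chain ketone, the dienylketene closes by thermal 6π-electrocyclisation; either way the C3a–C4 bond forms and prototropic shifts aromatise the new ring to the 4,6-diol. The closest known reactions are dioxinone thermolysis to acylketenes with cyclisation–aromatisation to resorcylates and the dienylketene electrocyclisation of vinylketene benzannulations; C-acylation of a furan-3(2H)-one by a tethered ketene is the untested part. The one new ring closes in a six-membered 6-exo-dig sense (ketene C=O exocyclic) or, in the pericyclic reading, by disrotatory 6π closure. No stereocentre is created, and the spiro carbon has no α-hydrogen and cannot racemise under neutral heating. The step needs Claisen-type C-acylation through C4 and not aldol folding or O-acylation: the preformed furanone fixes O1 and the C3 ketone so that C4 is the only nucleophilic carbon within reach, every hydroxyl is capped so nothing else intercepts the ketene, and high dilution keeps the new phenols of 19 from capturing 18 of another molecule.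

Step 14
Reactants: 19 benzannulated spiro compound (four aryl benzyl ethers, benzyl ketal)
Product: 20 (2S,8'R)-3',4,5',6,8'-pentahydroxy-2',8'-bis(4-hydroxyphenyl)-8'H-spiro[1-benzofuran-2,9'-furo[2,3-h]chromene]-3,4'-dione (CNP0283000.1)
Conditions: H2 (1 atm), Pd/C, THF/MeOH, 25 °C
Reagents that add atoms: none
Why: Hydrogenolysis over Pd/C cleaves the four aryl benzyl ethers and the O–CH2Ph bond of the benzyl ketal in one operation without breaking a bond at either stereocentre, and the freed hemiketal settles by ring–chain tautomerism in the hydrogen-bonded natural configuration.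

**Compound list**

1 | kaempferol | O=c1c(O)c(-c2ccc(O)cc2)oc2cc(O)cc(O)c12 | starting material
2 | kaempferol 3,5,7,4'-tetraacetate | O=c1c(OC(C)=O)c(-c2ccc(OC(C)=O)cc2)oc2cc(OC(C)=O)cc(OC(C)=O)c12 | intermediate
3 | 3,5,4'-tri-O-acetylkaempferol | O=c1c(OC(C)=O)c(-c2ccc(OC(C)=O)cc2)oc2cc(O)cc(OC(C)=O)c12 | intermediate
4 | 3,5,4'-tri-O-acetyl-7-O-(methoxymethyl)kaempferol | O=c1c(OC(C)=O)c(-c2ccc(OC(C)=O)cc2)oc2cc(OCOC)cc(OC(C)=O)c12 | intermediate
5 | 3,5,4'-tri-O-benzyl-7-O-(methoxymethyl)kaempferol | O=c1c(OCc3ccccc3)c(-c2ccc(OCc3ccccc3)cc2)oc2cc(OCOC)cc(OCc3ccccc3)c12 | intermediate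
6 | 3,5,4'-tri-O-benzylkaempferol | O=c1c(OCc3ccccc3)c(-c2ccc(OCc3ccccc3)cc2)oc2cc(O)cc(OCc3ccccc3)c12 | intermediate
7 | 4'-benzyloxyacetophenone | CC(=O)c1ccc(OCc2ccccc2)cc1 | starting material
8 | methyl 3-[4-(benzyloxy)phenyl]-3-oxopropanoate | COC(=O)CC(=O)c1ccc(OCc2ccccc2)cc1 | intermediate
9 | methyl 3-[4-(benzyloxy)phenyl]-2-diazo-3-oxopropanoate | COC(=O)C(=[N+]=[N-])C(=O)c1ccc(OCc2ccccc2)cc1 | intermediate
10 | methyl 3-[4-(benzyloxy)phenyl]-2,3-dioxopropanoate | COC(=O)C(=O)C(=O)c1ccc(OCc2ccccc2)cc1 | intermediate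
11 | methyl (2R)-3-[4-(benzyloxy)phenyl]-2-{3,5-bis(benzyloxy)-2-[4-(benzyloxy)phenyl]-7-hydroxy-4-oxo-4H-chromen-8-yl}-2-hydroxy-3-oxopropanoate (open-chain keto alcohol) | COC(=O)[C@](O)(C(=O)c1ccc(OCc2ccccc2)cc1)c1c(O)cc(OCc3ccccc3)c2c(=O)c(OCc3ccccc3)c(-c3ccc(OCc4ccccc4)cc3)oc12 | intermediate (not isolated)
12 | methyl (8R,9R)-3,5-bis(benzyloxy)-2,8-bis[4-(benzyloxy)phenyl]-8,9-dihydroxy-4-oxo-8,9-dihydro-4H-furo[2,3-h]chromene-9-carboxylate | COC(=O)[C@@]1(O)c2c(cc(OCc5ccccc5)c3c(=O)c(OCc5ccccc5)c(-c4ccc(OCc5ccccc5)cc4)oc23)O[C@]1(O)c1ccc(OCc2ccccc2)cc1 | intermediate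
13 | methyl (8R,9R)-3,5,8-tris(benzyloxy)-2,8-bis[4-(benzyloxy)phenyl]-9-hydroxy-4-oxo-8,9-dihydro-4H-furo[2,3-h]chromene-9-carboxylate | COC(=O)[C@@]1(O)c2c(cc(OCc5ccccc5)c3c(=O)c(OCc5ccccc5)c(-c4ccc(OCc5ccccc5)cc4)oc23)O[C@]1(OCc1ccccc1)c1ccc(OCc2ccccc2)cc1 | intermediate
14 | 2,2,6-trimethyl-4H-1,3-dioxin-4-one | CC1=CC(=O)OC(C)(C)O1 | starting material
15 | 2,2-dimethyl-6-(2-oxopropyl)-4H-1,3-dioxin-4-one | CC(=O)CC1=CC(=O)OC(C)(C)O1 | intermediate
16 | 6-{4-[(8R,9S)-3,5,8-tris(benzyloxy)-2,8-bis[4-(benzyloxy)phenyl]-9-hydroxy-4-oxo-8,9-dihydro-4H-furo[2,3-h]chromen-9-yl]-2,4-dioxobutyl}-2,2-dimethyl-4H-1,3-dioxin-4-one (diketo-dioxinone) | CC1(C)OC(=O)C=C(CC(=O)CC(=O)[C@@]2(O)c3c(cc(OCc6ccccc6)c4c(=O)c(OCc6ccccc6)c(-c5ccc(OCc6ccccc6)cc5)oc34)O[C@]2(OCc2ccccc2)c2ccc(OCc3ccccc3)cc2)O1 | intermediate (not isolated)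
17 | (2S,8'R)-3',5',8'-tris(benzyloxy)-2',8'-bis[4-(benzyloxy)phenyl]-5-[(2,2-dimethyl-4-oxo-4H-1,3-dioxin-6-yl)methyl]-8'H-spiro[furan-2,9'-furo[2,3-h]chromene]-3,4'-dione | O=C1C=C(CC7=CC(=O)OC(C)(C)O7)O[C@@]12c1c(cc(OCc9ccccc9)c3c(=O)c(OCc9ccccc9)c(-c4ccc(OCc9ccccc9)cc4)oc13)O[C@]2(OCc9ccccc9)c1ccc(OCc9ccccc9)cc1 | intermediate (key-step precursor)
18 | acylketene: as 17, with the C5 substituent CH2–C(=O)–CH=C=O | O=C1C=C(CC(=O)C=C=O)O[C@@]12c1c(cc(OCc9ccccc9)c3c(=O)c(OCc9ccccc9)c(-c4ccc(OCc9ccccc9)cc4)oc13)O[C@]2(OCc9ccccc9)c1ccc(OCc9ccccc9)cc1 | intermediate (not isolated)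
19 | (2S,8'R)-3',5',8'-tris(benzyloxy)-2',8'-bis[4-(benzyloxy)phenyl]-4,6-dihydroxy-8'H-spiro[1-benzofuran-2,9'-furo[2,3-h]chromene]-3,4'-dione | O=C1c2c(O)cc(O)cc2O[C@@]12c1c(cc(OCc9ccccc9)c3c(=O)c(OCc9ccccc9)c(-c4ccc(OCc9ccccc9)cc4)oc13)O[C@]2(OCc9ccccc9)c1ccc(OCc9ccccc9)cc1 | intermediate (key-step product)
20 | (2S,8'R)-3',4,5',6,8'-pentahydroxy-2',8'-bis(4-hydroxyphenyl)-8'H-spiro[1-benzofuran-2,9'-furo[2,3-h]chromene]-3,4'-dione (CNP0283000.1) | O=C1c2c(O)cc(O)cc2O[C@@]12c1c(cc(O)c3c(=O)c(O)c(-c4ccc(O)cc4)oc13)O[C@]2(O)c1ccc(O)cc1 | target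

**Totals**

Total steps: 14. Longest linear sequence: 10 steps (1–5, 9, 10, 12, 13, 14).

**Steps most likely to fail**

Step 13 (key step). The acylketene may be consumed by intermolecular capture or oligomerisation, or the vinylogous-ester carbon C4 may be too weak a nucleophile for ring closure to compete. The fallback sets out from 17 and uses anionic ester condensation in place of the thermal ketene acylation. Heating 17 in toluene containing methanol (100 °C) traps the ketene as the methyl β-keto ester F1. Treatment of F1 with Mg(OMe)2 in methanol (25 → 60 °C) should then bring about the base-mediated intramolecular Claisen cyclisation–aromatisation known for polyketo esters giving acylphloroglucinols: the dienolate formed at the C5 methylene attacks the ester through C4. The fallback rejoins the route at 19.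

Step 12. Addition of the dianion to the hindered ester, which also carries an α-alkoxide, may be too slow, and the diketo-dioxinone may fold by the aldol mode before it is cyclodehydrated. The fallback sets out from 13 and replaces the ester by an aldehyde as the electrophile. LiBH4 (THF, 0 °C) should reduce the α-hydroxy ester to the diol F2, the pyranone carbonyl being a far poorer electrophile. Parikh–Doering oxidation (SO3·pyridine, DMSO, iPr2NEt) gives the α-hydroxy aldehyde F3. Aldol addition of the dianion of 15 (LDA, THF, −78 °C) gives the β-hydroxy ketone F4 as a mixture of carbinol epimers. Dess–Martin oxidation converts F4 into 16, which is cyclodehydrated as in step 12, so the fallback rejoins the route at 17.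

Step 9. Facial selectivity may be eroded by copper bound to the flavonol oxygens instead of the ligand or by an uncatalysed background reaction, and some attack through C6 is possible. The fallback sets out from 6 and 10 and replaces asymmetric catalysis by resolution. Sc(OTf)3 (5 mol%, CH2Cl2, 25 °C) should give the racemic hemiketal ester F5. Ketalisation with benzyl alcohol as in step 10 gives the racemic benzyl ketal ester F6. Preparative chromatography on a chiral stationary phase then delivers the required enantiomer, and the fallback rejoins the route at 13.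

**Further compounds**

F1 | step 13 | methyl 4-[(2S,8'R)-3',5',8'-tris(benzyloxy)-2',8'-bis[4-(benzyloxy)phenyl]-3,4'-dioxo-8'H-spiro[furan-2,9'-furo[2,3-h]chromen]-5-yl]-3-oxobutanoate | O=C1C=C(CC(=O)CC(=O)OC)O[C@@]12c1c(cc(OCc9ccccc9)c3c(=O)c(OCc9ccccc9)c(-c4ccc(OCc9ccccc9)cc4)oc13)O[C@]2(OCc9ccccc9)c1ccc(OCc9ccccc9)cc1
F2 | step 12 | diol: 13 with CO2Me reduced to CH2OH, configuration of 13 | OC[C@@]1(O)c2c(cc(OCc5ccccc5)c3c(=O)c(OCc5ccccc5)c(-c4ccc(OCc5ccccc5)cc4)oc23)O[C@]1(OCc1ccccc1)c1ccc(OCc2ccccc2)cc1
F3 | step 12 | α-hydroxy aldehyde: 13 with CO2Me replaced by CHO, configuration of 13 | O=C[C@@]1(O)c2c(cc(OCc5ccccc5)c3c(=O)c(OCc5ccccc5)c(-c4ccc(OCc5ccccc5)cc4)oc23)O[C@]1(OCc1ccccc1)c1ccc(OCc2ccccc2)cc1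
F4 | step 12 | aldol adduct: 16 with the ketone next to the carbinol carbon as CH(OH), mixture of epimers at that carbon | CC1(C)OC(=O)C=C(CC(=O)CC(O)[C@@]2(O)c3c(cc(OCc6ccccc6)c4c(=O)c(OCc6ccccc6)c(-c5ccc(OCc6ccccc6)cc5)oc34)O[C@]2(OCc2ccccc2)c2ccc(OCc3ccccc3)cc2)O1
F5 | step 9 | racemic hemiketal ester (racemate of 12) | COC(=O)C1(O)c2c(cc(OCc5ccccc5)c3c(=O)c(OCc5ccccc5)c(-c4ccc(OCc5ccccc5)cc4)oc23)OC1(O)c1ccc(OCc2ccccc2)cc1
F6 | step 9 | racemic benzyl ketal ester (racemate of 13) | COC(=O)C1(O)c2c(cc(OCc5ccccc5)c3c(=O)c(OCc5ccccc5)c(-c4ccc(OCc5ccccc5)cc4)oc23)OC1(OCc1ccccc1)c1ccc(OCc2ccccc2)cc1
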